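## Structural features

The target 30 is a eudesmane: two fused six-membered carbocycles, ring A (C1–C5, C10) and ring B (C5–C10), sharing the C5–C10 bond. A tetrasubstituted C4=C5 alkene sits at the ring fusion, methyl C15 is on C4 and the angular methyl C14 is on quaternary C10. There are four stereocentres: C3 (S, β-oxygen), C7 (R, β side chain, equatorial), C8 (R, β-acetoxy, axial) and C10 (R, β-methyl). C7 and C8 are vicinal and cis, the C8 acetoxy group is syn-axial to C14, and C3 stands alone on the far side of the alkene. Three different oxygen functions must be kept apart: the allylic (E)-3-methylpent-2-enoate at C3, the acetate at C8 and the methyl acrylate (C11=C13, C12) on C7. The fragile points are the allylic C3 ester (ionisation, allylic transposition), the β,β-disubstituted enoate (deconjugation under base), the acrylate (Michael acceptor, conjugate reduction) and the C8 acetate, whose loss would let O8 lactonise onto C12. The real difficulty is quaternary C10 in the correct relation to C7 and C8, with ring A oxygenated at C3 only. The key step exploits the run C15–C4=C5–C6–C7 with its three-carbon branch: it is the methyl-capped alkyne and isopropenyl stereocentre released when the ring of (R)-carvone (1) is cleaved. The C4=C5 alkene, flanked by C3 and C10, is then the alkyne-derived bond of a cyclohexa-1,4-diene, so rings A and B can close together in one [4+2] event with a C10=C1–C2=C3 diene.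

## Logic of the disconnections

30 is cut at the C3–O acyl bond into 28 and 29. The most ionisable ester is therefore made last, and 29 is commercial. The forward acylation must neither deconjugate 29 nor break the C3–O bond of 28.

28 is traced through 27, 26 and 25 to 23 by removing the C3–H carbinol bond and the C12–O bonds. In 23 the C3 ketone deactivates C4=C5, so C11=C13 is the only electron-rich alkene when C12 is oxidised. The gain is an ordinary isopropenyl group. The demands are oxidation at C12 and not at C7, and later hydride delivery to C3 from the α face without touching the acrylate.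

23 is traced through 22 to 21 by restoring C1=C2 and deleting the C3 carbonyl. This leaves ring A as an unoxygenated 1,4-diene whose C3 is the only doubly allylic carbon. The forward steps must oxidise C3 alone and then reduce only the less substituted arm of the dienone.

21 is traced through 20, 19 and 18 to 17 by changing the C8–O acyl bond to a silyl ether and inverting C8. The 8α (equatorial) epimer is wanted because it secures the facial outcome of ring formation. The demand is hydride attack on 19 from the α face without moving C11=C13 into conjugation.

17 is cut at C3–C4 and C5–C10 to 15 (key step). Two rings, two skeletal bonds and the C10 stereocentre disappear and an acyclic chain remains. The forward step needs reactivity at a trisubstituted diene terminus and control of the C10 face by C7 and C8.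

15 is cut at C1–C2 and C10–C14 to 12 and 13 (through 14). Syn-carbometalation of a terminal alkyne fixes the 8E geometry that the cycloaddition requires. The demand is that the terminal alkyne reacts and C4≡C5 does not.

12 is traced through 11 to 9 and 10 by cutting C9–C10 and the O–Si bond. A terminal epoxide is opened at C9 only, so C8 keeps its configuration, and the two-carbon nucleophile is commercial.

9 is traced through 7 and 6 to 4 (by way of 8 and 5) by removing the C8–O bond. C8 is α to the aldehyde carbon C9 of 4, so enamine catalysis can place the oxygen. 4 has a single stereocentre, and the catalyst must override it.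

4 is traced through 2 to 1 (by way of 3) by rejoining alkyne carbon C4 to aldehyde carbon C9 and removing the epoxide oxygen. 1 supplies ten of the fifteen skeletal carbons and the C7 stereocentre. The forward fragmentation must outrun hydrazone formation at the product aldehyde.

## Other disconnections considered

Alternative 1: The cut is C5–C6 and C9–C10, giving the cis-fused adduct A1. Forward, 2-methoxy-5-methyl-1,4-benzoquinone A2 and 2-(trimethylsilyloxy)buta-1,3-diene A3 would undergo a Diels–Alder reaction under a chiral Lewis acid made from TiCl2(OCHMe2)2 and 1,1'-bi-2-naphthol. Chelation between the methoxy oxygen and the C4 carbonyl would direct the diene to the methyl-bearing alkene.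
- In its favour: quaternary C10 is set by the catalyst, C3 and C8 carry oxygen from the start, and the C7=C8 silyl enol ether is a regiodefined handle for C7 substitution.
- Against it here: A1 holds only eleven of the fifteen skeletal carbons, lacking C15 and the C7 side chain. C1 must be deoxygenated, C4 must gain a methyl group and become part of C4=C5, and C7 and C8 stereochemistry must still be built.
- Comparison: the chosen plan finishes the whole skeleton in its key step, whereas A1 needs a long series of functional-group changes, so step economy favours the chosen plan. The mechanism is a concerted, Lewis-acid-activated cycloaddition rather than a metal-mediated stepwise one. A1 is the better on absolute stereocontrol (either enantiomer from the catalyst, no chiral-pool dependence) and on C3 oxidation (no C–H oxidation needed), and its reagents are less air-sensitive than Ni(cod)2.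

Alternative 2: The cut is C7–C8, giving 8α-hydroxyeudesma-4,11-dien-3-one A4. Forward, Me2AlCl would activate the C8 aldehyde of A5, which would undergo a carbonyl-ene reaction with the prenyl alkene on C5, a hydrogen of a C11 methyl moving to oxygen.
- In its favour: A4 already has the ring A enone, C15, the isopropenyl group and trans-diequatorial C7/C8. It is the C8 epimer of deacetylated 23, so steps 14 and 15 of the chosen route would not be needed.
- Against it here: quaternary C10 must be made enantioselectively in the monocyclic enone A5 by separate asymmetric chemistry. The Lewis acid can also trigger cationic (Prins-type) pathways at the prenyl group. C8 would have to be inverted with the enone present.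
- Comparison: the chair-like transition state relays C10 to C7 and C8, which is equal in reliability to the relay from C7 and C8 to C10 in the chosen plan. Ring A oxidation level is better handled in A4. Overall step count is on a par or lower only if A5 can be reached in few steps, which is the uncertain part. The chosen plan takes its absolute configuration from 1 directly.

Alternative 3: The cut is C9–C10, giving the dienone A6. Forward, KOt-Bu would form the phenolate of the phenol tosylate A7, whose para carbon C10 would displace the primary tosylate at C9.
- In its favour: no transition metal, ring A comes from an aromatic, and the C3 oxygen is the phenol oxygen. A6 is a cross-conjugated dienone of the kind the chosen route reaches only at 22, so the chromium oxidation is spared.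
- Against it here: the ortho carbon C4 is equally placed for a six-membered closure and would give the linearly conjugated dienone. The side chain of A7 with its C7 and C8 stereocentres has no chiral-pool source as direct as 1. Elimination of the tosylate and intermolecular O-alkylation compete.
- Comparison: facial control at C10 rests on the same equatorial C7/C8 chair argument and is equal. The mechanism is a dearomatising SN2 alkylation rather than a cycloaddition, forming one ring and one bond instead of two. Step economy after the key step is better by one or two steps, but the synthesis of A7 is expected to cost at least as much as the eight steps to 15.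

Key step: step 9

Remarks on the chemistry:
- Eudesmane numbering (C1–C15) is used for every intermediate, open-chain ones included.
- The structures of 15 and 17 were re-derived from 30 and no correction was needed. They carry 7R, the 8E diene, C8 epimeric to the target and C14 cis to C11. The C10 descriptor is S while C1 is olefinic and R once C1 is saturated, without any change in space.
- Three design decisions are made. The 8E diene of 15 is set by syn-carbometalation instead of by olefination of a methyl ketone. The 8α silyl ether is kept because only this epimer lets C7 and C8 both be equatorial in the ring-forming chair. C8 is inverted before ring A is oxidised, so no hydride step has to choose between two carbonyl groups.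
- The nickelacycle 16 is drawn without its phosphite ligands.

## Route

Step 1
Reactants: 1 (R)-carvone
Product: 2 (1R,4R,6R)-1-methyl-4-(prop-1-en-2-yl)-7-oxabicyclo[4.1.0]heptan-2-one
Conditions: H2O2 (30% aq.), NaOH (cat.), MeOH, 0 °C
Reagents that add atoms: hydrogen peroxide, OO
Why: Weitz–Scheffer epoxidation: hydroperoxide anion adds conjugately to the enone only and leaves the isopropenyl alkene alone. Attack trans to the isopropenyl group is expected, but both epoxide stereocentres are erased in step 2.

Step 2
Reactants: 2 carvone epoxide
Product: 4 (3S)-3-(prop-1-en-2-yl)hept-5-ynal, via epoxy tosylhydrazone 3 (not isolated)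
Conditions: TsNHNH2 (1.0 equiv), CH2Cl2/AcOH (1:1), −20 °C to rt
Reagents that add atoms: none
Why: Eschenmoser–Tanabe fragmentation: hydrazone 3 opens the epoxide to an alkoxy azoalkene, which fragments with loss of N2 and sulfinate to the methyl-capped C4≡C5 alkyne and the C9 aldehyde. The C7 stereocentre is not touched, and one equivalent of hydrazide limits condensation with the product aldehyde.

Step 3
Reactants: 4 ynal
Product: 6 (2R,3R)-2-(anilinooxy)-3-(prop-1-en-2-yl)hept-5-yn-1-ol, via aminooxy aldehyde 5 (not isolated)
Conditions: PhNO, L-proline (20 mol%), DMSO, rt; then NaBH4, MeOH, 0 °C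
Reagents that add atoms: nitrosobenzene, O=Nc1ccccc1
Why: Proline-catalysed α-aminoxylation (enamine catalysis, O-selective nitroso aldol), then reduction in the same flask. L-proline is expected to deliver oxygen in its usual (R)-2-oxy sense, which is the 8R carbinol needed here, with catalyst control overriding the β-stereocentre C7. Immediate reduction keeps the labile α-oxy aldehyde from epimerising.

Step 4
Reactants: 6 anilinooxy alcohol
Product: 7 (2R,3R)-3-(prop-1-en-2-yl)hept-5-yne-1,2-diol
Conditions: Zn dust, AcOH, THF, rt
Reagents that add atoms: none
Why: Reductive N–O cleavage by dissolving zinc. The alkyne, the alkene and both stereocentres are inert to it.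

Step 5
Reactants: 7 diol
Product: 9 (2R)-2-[(3R)-2-methylhept-1-en-5-yn-3-yl]oxirane, via monotosylate 8 (not isolated)
Conditions: NaH (2.5 equiv), 1-(p-toluenesulfonyl)imidazole, THF, 0 °C to rt
Reagents that add atoms: none
Why: The primary alkoxide is sulfonylated selectively and the C8 alkoxide then closes onto C9 (intramolecular Williamson reaction, SN2). The C8–O bond is never broken, so C8 keeps its configuration.

Step 6
Reactants: 9 epoxide; 10 lithium acetylide–ethylenediamine complex
Product: 11 (4S,5R)-5-(prop-1-en-2-yl)nona-1,7-diyn-4-ol
Conditions: LiC≡CH·H2NCH2CH2NH2 (3 equiv), DMSO, rt; then H2O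
Reagents that add atoms: none
Why: SN2 opening of a terminal epoxide by acetylide at the unhindered C9 forms C9–C10 and leaves C8 untouched. The internal alkyne has no acidic hydrogen and should be inert at room temperature.

Step 7
Reactants: 11 diynol
Product: 12 tert-butyl(dimethyl){[(4S,5R)-5-(prop-1-en-2-yl)nona-1,7-diyn-4-yl]oxy}silane
Conditions: TBSCl, imidazole, DMF, rt
Reagents that add atoms: tert-butyldimethylsilyl chloride, CC(C)(C)[Si](C)(C)Cl
Why: Standard silylation of a secondary alcohol. The bulky silyl ether is inert to the aluminium, palladium and nickel reagents that follow and serves as the equatorial anchor in step 9.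

Step 8
Reactants: 12 silyl ether; 13 vinyl bromide
Product: 15 (5R,6S,8E)-6-(tert-butyldimethylsilyloxy)-8-methyl-5-(prop-1-en-2-yl)undeca-8,10-dien-2-yne, via alkenylalane 14 (not isolated)
Conditions: Me3Al (2.5 equiv), Cp2ZrCl2 (0.3 equiv), CH2Cl2, 0 °C to rt; then CH2=CHBr, Pd(PPh3)4 (5 mol%), ZnCl2 (0.5 equiv), THF, rt
Reagents that add atoms: trimethylaluminium, C[Al](C)C
Why: Zirconium-catalysed carboalumination (Negishi) adds methyl and aluminium syn across the terminal alkyne, methyl going to C10, so C9 and the metal are trans. Cross-coupling of alane 14 with vinyl bromide on zerovalent palladium, with zinc co-catalysis, proceeds with retention and fixes the 8E diene. The terminal alkyne should carbometalate much faster than the dialkyl alkyne C4≡C5, and the isopropenyl group is inert to the achiral zirconocene.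

Step 9
Reactants: 15 dienyne
Product: 17 (7R,8S,10S)-8α-(tert-butyldimethylsilyloxy)eudesma-1,4,11-triene, via nickelacycle 16 (not isolated)
Conditions: Ni(cod)2 (10 mol%), P(O-2-biphenylyl)3 (30 mol%), degassed THF, rt to 55 °C
Reagents that add atoms: none
Why: Zerovalent nickel carrying the bulky, π-accepting phosphite binds the C4≡C5 alkyne and the s-cis C10=C1–C2=C3 diene and undergoes oxidative cyclisation, forming C5–C10 and the allyl–alkenyl nickelacycle 16; reductive elimination then joins C3 to C4 and frees the catalyst. The closest known reaction type is the nickel-catalysed intramolecular [4+2] cycloaddition of dienynes with unactivated alkynes, of which a trisubstituted diene terminus is a demanding member. Ring B closes in the oxidative cyclisation as a six-membered ring through the four-atom tether C6–C9 (exo with respect to both the alkyne and the diene terminus), and ring A closes in the reductive elimination as the cyclohexa-1,4-diene whose C4=C5 bond is the former alkyne. The one new stereocentre, C10, is set by the substrate: the forming ring B adopts a chair with the C7 isopropenyl and C8 silyloxy groups both equatorial, the C10–C1 bond stays in the diene plane and is equatorial, and C14 is forced axial on the face of C11. The 8E geometry puts the tether outside and C14 inside the diene, and the other chair would need both substituents axial with the silyloxy group syn-axial to C14, so high facial selectivity is expected. Chemoselectivity is needed against alkyne oligomerisation and against the isopropenyl alkene; intramolecularity, dilution and the weak binding of a 1,1-disubstituted alkene should secure it. Regiochemistry is fixed by the tether, and the low temperature avoids hydrogen shifts in the diene.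

Step 10
Reactants: 17 silyl ether
Product: 18 (7R,8S,10S)-eudesma-1,4,11-trien-8α-ol
Conditions: Bu4NF, THF, rt
Reagents that add atoms: none
Why: Fluoride-induced desilylation. The skipped diene cannot aromatise because C10 is quaternary.

Step 11
Reactants: 18 8α-alcohol
Product: 19 (7R,10S)-eudesma-1,4,11-trien-8-one
Conditions: Dess–Martin periodinane, NaHCO3, CH2Cl2, 0 °C to rt
Reagents that add atoms: none
Why: Dess–Martin oxidation under buffered, near-neutral conditions should not shift C11=C13 into conjugation with the new ketone. The reagent does not attack the doubly allylic C3.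

Step 12
Reactants: 19 ketone
Product: 20 (7R,8R,10S)-eudesma-1,4,11-trien-8β-ol
Conditions: LiBH(s-Bu)3, THF, −78 °C; then NaOH, H2O2, 0 °C
Reagents that add atoms: none
Why: The hindered hydride should attack C8 along the equatorial path from the α face, because the axial β path is blocked by the syn-axial C14 methyl. This gives the axial 8β alcohol cis to the C7 substituent, the usual result for 2-alkenylcyclohexanones with bulky borohydrides.

Step 13
Reactants: 20 8β-alcohol
Product: 21 (7R,8R,10S)-8β-acetoxyeudesma-1,4,11-triene
Conditions: Ac2O, DMAP (cat.), pyridine, CH2Cl2, rt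
Reagents that add atoms: acetic anhydride, CC(=O)OC(C)=O
Why: DMAP-catalysed acylation. The axial hydroxyl has only one syn-axial methyl neighbour and should acetylate normally, and the acetate then protects O8 through all later oxidations.

Step 14
Reactants: 21 acetate
Product: 22 (7R,8R,10S)-8β-acetoxyeudesma-1,4,11-trien-3-one
Conditions: CrO3 (15 equiv), 3,5-dimethylpyrazole (15 equiv), CH2Cl2, −20 °C
Reagents that add atoms: chromium trioxide CrO3, O=[Cr](=O)=O
Why: Allylic oxidation by the CrO3–3,5-dimethylpyrazole complex. C3 is the only doubly allylic methylene and C10 is quaternary, so the cross-conjugated dienone should form without aromatisation. The singly allylic C6, C15 and C12 positions react more slowly.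

Step 15
Reactants: 22 dienone
Product: 23 (7R,8R,10R)-8β-acetoxyeudesma-4,11-dien-3-one
Conditions: [(Ph3P)CuH]6 (0.4 equiv), H2O (5 equiv), toluene/THF, rt
Reagents that add atoms: none
Why: Conjugate reduction by the hexameric copper hydride: hydride adds to the β-monosubstituted C1 and not to the fully substituted C5, and the copper enolate is protonated at C2. Isolated alkenes and the acetate do not react.

Step 16
Reactants: 23 enone
Product: 25 (7R,8R,10R)-8β-acetoxy-3-oxoeudesma-4,11(13)-dien-12-al, via allylic alcohol 24 (not isolated)
Conditions: SeO2 (0.5 equiv), t-BuOOH (3 equiv), CH2Cl2, rt; then MnO2, CH2Cl2, rt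
Reagents that add atoms: selenium dioxide SeO2, O=[Se]=O; tert-butyl hydroperoxide, CC(C)(C)OO
Why: SeO2 allylic oxidation (ene reaction, then [2,3]-sigmatropic shift) at the only electron-rich alkene, since C4=C5 is deactivated by the C3 carbonyl. The methyl C12 should react in preference to the methine C7, which is hindered and flanked by the C8 acetate. MnO2 converges the alcohol 24 and aldehyde onto 25.

Step 17
Reactants: 25 enal
Product: 26 (7R,8R,10R)-8β-acetoxy-3-oxoeudesma-4,11(13)-dien-12-oic acid
Conditions: NaClO2, NaH2PO4, 2-methylbut-2-ene, t-BuOH/H2O, rt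
Reagents that add atoms: sodium chlorite NaClO2, [Na+].[O-]Cl=O
Why: Pinnick oxidation: chlorous acid oxidises the aldehyde only, and the alkene scavenger removes HOCl before it can reach C4=C5 or C11=C13.

Step 18
Reactants: 26 acid
Product: 27 methyl (7R,8R,10R)-8β-acetoxy-3-oxoeudesma-4,11(13)-dien-12-oate
Conditions: MeI, K2CO3, DMF, rt
Reagents that add atoms: iodomethane, CI
Why: SN2 O-alkylation of the carboxylate. It is preferred to a diazoalkane, which could add to the acrylate as a 1,3-dipole, and the mild base leaves the acetate in place.

Step 19
Reactants: 27 keto ester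
Product: 28 methyl (3S,7R,8R,10R)-8β-acetoxy-3β-hydroxyeudesma-4,11(13)-dien-12-oate
Conditions: NaBH4, CeCl3·7H2O, MeOH, −78 to −40 °C
Reagents that add atoms: none
Why: Luche reduction: cerium-assisted 1,2-reduction of the enone, with axial hydride delivery to C3 from the α face, anti to C14, giving the pseudo-equatorial 3β (3S) alcohol. At low temperature the acrylate and the esters should be spared.

Step 20
Reactants: 28 allylic alcohol; 29 (E)-3-methylpent-2-enoic acid
Product: 30 methyl (3S,7R,8R,10R)-8β-acetoxy-3β-[(E)-3-methylpent-2-enoyloxy]eudesma-4,11(13)-dien-12-oate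
Conditions: DCC, DMAP (cat.), CH2Cl2, 0 °C to rt
Reagents that add atoms: none
Why: Steglich esterification. Carbodiimide activation under near-neutral conditions avoids the vinylketene pathway that would deconjugate or isomerise the enoate, and the C3–O bond is not broken, so 3S is kept.

## Compound list

1 | (R)-carvone, (5R)-2-methyl-5-(prop-1-en-2-yl)cyclohex-2-en-1-one | CC1=CC[C@H](CC1=O)C(C)=C | starting material
2 | (1R,4R,6R)-1-methyl-4-(prop-1-en-2-yl)-7-oxabicyclo[4.1.0]heptan-2-one (oxirane trans to isopropenyl) | C=C(C)[C@@H]1C[C@H]2O[C@@]2(C)C(=O)C1 | intermediate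
3 | p-toluenesulfonylhydrazone of 2 at the former carbonyl carbon, ring stereocentres as in 2 (not isolated) | C=C(C)[C@@H]1C[C@H]2O[C@@]2(C)C(=NNS(=O)(=O)c3ccc(C)cc3)C1 | intermediate
4 | (3S)-3-(prop-1-en-2-yl)hept-5-ynal | C=C(C)[C@@H](CC#CC)CC=O | intermediate
5 | (2R,3R)-2-(anilinooxy)-3-(prop-1-en-2-yl)hept-5-ynal (not isolated) | C=C(C)[C@@H](CC#CC)[C@@H](ONc1ccccc1)C=O | intermediate
6 | (2R,3R)-2-(anilinooxy)-3-(prop-1-en-2-yl)hept-5-yn-1-ol | C=C(C)[C@@H](CC#CC)[C@@H](ONc1ccccc1)CO | intermediate
7 | (2R,3R)-3-(prop-1-en-2-yl)hept-5-yne-1,2-diol | C=C(C)[C@@H](CC#CC)[C@@H](O)CO | intermediate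
8 | (2R,3R)-2-hydroxy-3-(prop-1-en-2-yl)hept-5-yn-1-yl 4-methylbenzenesulfonate (not isolated) | C=C(C)[C@@H](CC#CC)[C@@H](O)COS(=O)(=O)c1ccc(C)cc1 | intermediate
9 | (2R)-2-[(3R)-2-methylhept-1-en-5-yn-3-yl]oxirane | C=C(C)[C@@H](CC#CC)[C@@H]1CO1 | intermediate
10 | lithium acetylide–ethylenediamine complex | [Li]C#C.NCCN | starting material
11 | (4S,5R)-5-(prop-1-en-2-yl)nona-1,7-diyn-4-ol | C=C(C)[C@@H](CC#CC)[C@@H](O)CC#C | intermediate
12 | tert-butyl(dimethyl){[(4S,5R)-5-(prop-1-en-2-yl)nona-1,7-diyn-4-yl]oxy}silane | C=C(C)[C@@H](CC#CC)[C@@H](O[Si](C)(C)C(C)(C)C)CC#C | intermediate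
13 | vinyl bromide (bromoethene) | C=CBr | starting material
14 | dimethyl[(1E,4S,5R)-4-(tert-butyldimethylsilyloxy)-2-methyl-5-(prop-1-en-2-yl)non-1-en-7-yn-1-yl]alane (not isolated) | C=C(C)[C@@H](CC#CC)[C@@H](O[Si](C)(C)C(C)(C)C)C/C(C)=C/[Al](C)C | intermediate
15 | (5R,6S,8E)-6-(tert-butyldimethylsilyloxy)-8-methyl-5-(prop-1-en-2-yl)undeca-8,10-dien-2-yne | C=C(C)[C@@H](CC#CC)[C@@H](O[Si](C)(C)C(C)(C)C)C/C(C)=C/C=C | intermediate
16 | nickelacycle with C5–C10 formed and nickel bound to C4 and C3, ligands omitted (not isolated) | C=C(C)[C@H]1CC2=C(C)[Ni]CC=C[C@]2(C)C[C@@H]1O[Si](C)(C)C(C)(C)C | intermediate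
17 | (7R,8S,10S)-8α-(tert-butyldimethylsilyloxy)eudesma-1,4,11-triene | C=C(C)[C@H]1CC2=C(C)CC=C[C@]2(C)C[C@@H]1O[Si](C)(C)C(C)(C)C | intermediate
18 | (7R,8S,10S)-eudesma-1,4,11-trien-8α-ol | C=C(C)[C@H]1CC2=C(C)CC=C[C@]2(C)C[C@@H]1O | intermediate
19 | (7R,10S)-eudesma-1,4,11-trien-8-one | C=C(C)[C@H]1CC2=C(C)CC=C[C@]2(C)CC1=O | intermediate
20 | (7R,8R,10S)-eudesma-1,4,11-trien-8β-ol | C=C(C)[C@H]1CC2=C(C)CC=C[C@]2(C)C[C@H]1O | intermediate
21 | (7R,8R,10S)-8β-acetoxyeudesma-1,4,11-triene | C=C(C)[C@H]1CC2=C(C)CC=C[C@]2(C)C[C@H]1OC(C)=O | intermediate
22 | (7R,8R,10S)-8β-acetoxyeudesma-1,4,11-trien-3-one | C=C(C)[C@H]1CC2=C(C)C(=O)C=C[C@]2(C)C[C@H]1OC(C)=O | intermediate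
23 | (7R,8R,10R)-8β-acetoxyeudesma-4,11-dien-3-one | C=C(C)[C@H]1CC2=C(C)C(=O)CC[C@]2(C)C[C@H]1OC(C)=O | intermediate
24 | (7R,8R,10R)-8β-acetoxy-12-hydroxyeudesma-4,11(13)-dien-3-one (not isolated) | C=C(CO)[C@H]1CC2=C(C)C(=O)CC[C@]2(C)C[C@H]1OC(C)=O | intermediate
25 | (7R,8R,10R)-8β-acetoxy-3-oxoeudesma-4,11(13)-dien-12-al | C=C(C=O)[C@H]1CC2=C(C)C(=O)CC[C@]2(C)C[C@H]1OC(C)=O | intermediate
26 | (7R,8R,10R)-8β-acetoxy-3-oxoeudesma-4,11(13)-dien-12-oic acid | C=C(C(=O)O)[C@H]1CC2=C(C)C(=O)CC[C@]2(C)C[C@H]1OC(C)=O | intermediate
27 | methyl (7R,8R,10R)-8β-acetoxy-3-oxoeudesma-4,11(13)-dien-12-oate | C=C(C(=O)OC)[C@H]1CC2=C(C)C(=O)CC[C@]2(C)C[C@H]1OC(C)=O | intermediate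
28 | methyl (3S,7R,8R,10R)-8β-acetoxy-3β-hydroxyeudesma-4,11(13)-dien-12-oate | C=C(C(=O)OC)[C@H]1CC2=C(C)[C@@H](O)CC[C@]2(C)C[C@H]1OC(C)=O | intermediate
29 | (E)-3-methylpent-2-enoic acid | CC/C(C)=C/C(=O)O | starting material
30 | methyl (3S,7R,8R,10R)-8β-acetoxy-3β-[(E)-3-methylpent-2-enoyloxy]eudesma-4,11(13)-dien-12-oate (CNP0118541.1) | C=C(C(=O)OC)[C@H]1CC2=C(C)[C@@H](OC(=O)/C=C(\C)CC)CC[C@]2(C)C[C@H]1OC(C)=O | target

## Step count and least certain steps

Total step count: 20. Longest linear sequence: 20 steps, from 1 to 30; 10, 13 and 29 are bought and used directly.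

**Step 9 (key step).** The inside methyl C14 disfavours the s-cis diene, so oxidative cyclisation may be slow and give way to alkyne oligomerisation or double-bond migration in the diene. Facial selectivity may also be incomplete if the tether does not hold its chair. The fallback leaves metal catalysis for a purely thermal intramolecular Diels–Alder reaction. It sets out from 15 (degassed 1,2-dichlorobenzene, 2,6-di-tert-butyl-4-methylphenol as inhibitor, about 200 °C, sealed tube) and comes back at 17. The concerted path obeys the same chair argument, and no new compound is made (F0). A 1,5-hydrogen shift of the inside methyl is the process to watch at that temperature.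

**Step 8.** Carbometalation may also take place at the C4≡C5 alkyne, or alane 14 may be protonated before it couples, so that the diene is lost or formed as a mixture. The fallback builds the diene by carbonyl chemistry. It sets out from 9 and comes back at 15.
- 2-Lithio-2-methyl-1,3-dithiane (from 2-methyl-1,3-dithiane and n-BuLi, THF, −30 °C) should open the epoxide at C9 to the dithiane alcohol F1.
- Silylation (TBSCl, imidazole) gives the silyl ether F2.
- S-Methylation and hydrolysis (MeI, CaCO3, aqueous MeCN) unmask the methyl ketone F3.
- A Horner–Wadsworth–Emmons reaction with triethyl phosphonoacetate (NaH, THF) gives the (E)-enoate F4, the Z isomer being removed.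
- Reduction with (Me2CHCH2)2AlH gives the allylic alcohol F5, and MnO2 gives the enal F6.
- Wittig methylenation (Ph3P=CH2) returns to 15.

**Step 14.** Oxidation may occur at the singly allylic C6 or C15 positions, or the dienone may be degraded by the large excess of hexavalent chromium. The fallback replaces the metal-oxo oxidation by a radical peroxidation and elimination sequence. It sets out from 21 and comes back at 22. t-BuOOH with catalytic dirhodium tetrakis(caprolactamate), Rh2(C6H10NO)4, and K2CO3 should abstract the weakest (doubly allylic) hydrogen and give the C3 tert-butyl peroxide F7. A Kornblum–DeLaMare elimination (Et3N, CH2Cl2) then converts F7 to 22.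

**Step 16.** The ene step may take the C7 hydrogen instead of a C12 hydrogen (hydroxylation at C7), or oxidation may occur next to the ketone. The fallback changes from selenium chemistry to an ene-type chlorination followed by oxidation. It sets out from 23 and comes back at 25. HOCl generated from Ca(OCl)2 and CO2 (CH2Cl2/H2O, 0 °C) should chlorinate only the isopropenyl group and give the allylic chloride F8. Trimethylamine N-oxide in DMSO then oxidises F8 to 25.

**Step 3.** Catalyst and C7 may be mismatched, or aldehyde 5 may epimerise or oligomerise before it is reduced, which would lower the diastereoselectivity at C8. The fallback forms a C–Cl bond and uses inversion instead of direct C–O bond formation. It sets out from 4 and comes back at 9. Organocatalytic α-chlorination (N-chlorosuccinimide, trans-2,5-diphenylpyrrolidine in the enantiomer that installs the 2S chloride, CH2Cl2) gives the chloro aldehyde F9. Reduction in the same flask (NaBH4, MeOH) gives the chlorohydrin F10, and KOH in ethanol closes the epoxide with inversion at C8 to return to 9.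

## Further compounds

F0 | step 9 | none | none
F1 | step 8 | (2S,3R)-1-(2-methyl-1,3-dithian-2-yl)-3-(prop-1-en-2-yl)hept-5-yn-2-ol | C=C(C)[C@@H](CC#CC)[C@@H](O)CC1(C)SCCCS1
F2 | step 8 | tert-butyldimethylsilyl ether of F1 | C=C(C)[C@@H](CC#CC)[C@@H](O[Si](C)(C)C(C)(C)C)CC1(C)SCCCS1
F3 | step 8 | (4S,5R)-4-(tert-butyldimethylsilyloxy)-5-(prop-1-en-2-yl)non-7-yn-2-one | C=C(C)[C@@H](CC#CC)[C@@H](O[Si](C)(C)C(C)(C)C)CC(C)=O
F4 | step 8 | ethyl (2E,5S,6R)-5-(tert-butyldimethylsilyloxy)-3-methyl-6-(prop-1-en-2-yl)dec-2-en-8-ynoate | C=C(C)[C@@H](CC#CC)[C@@H](O[Si](C)(C)C(C)(C)C)C/C(C)=C/C(=O)OCC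
F5 | step 8 | (2E,5S,6R)-5-(tert-butyldimethylsilyloxy)-3-methyl-6-(prop-1-en-2-yl)dec-2-en-8-yn-1-ol | C=C(C)[C@@H](CC#CC)[C@@H](O[Si](C)(C)C(C)(C)C)C/C(C)=C/CO
F6 | step 8 | (2E,5S,6R)-5-(tert-butyldimethylsilyloxy)-3-methyl-6-(prop-1-en-2-yl)dec-2-en-8-ynal | C=C(C)[C@@H](CC#CC)[C@@H](O[Si](C)(C)C(C)(C)C)C/C(C)=C/C=O
F7 | step 14 | (7R,8R,10S)-3-(tert-butylperoxy)eudesma-1,4,11-trien-8β-yl acetate, C3 configuration open | C=C(C)[C@H]1CC2=C(C)C(OOC(C)(C)C)C=C[C@]2(C)C[C@H]1OC(C)=O
F8 | step 16 | (7R,8R,10R)-8β-acetoxy-12-chloroeudesma-4,11(13)-dien-3-one | C=C(CCl)[C@H]1CC2=C(C)C(=O)CC[C@]2(C)C[C@H]1OC(C)=O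
F9 | step 3 | (2S,3R)-2-chloro-3-(prop-1-en-2-yl)hept-5-ynal | C=C(C)[C@@H](CC#CC)[C@H](Cl)C=O
F10 | step 3 | (2S,3R)-2-chloro-3-(prop-1-en-2-yl)hept-5-yn-1-ol | C=C(C)[C@@H](CC#CC)[C@H](Cl)CO
A1 | alternative 1 | cis-fused 3-methoxy-10-methyl-8-(trimethylsilyloxy)octalin-1,4-dione (target numbering, 5β-H, 10β-methyl) | COC1=CC(=O)[C@]2(C)CC(O[Si](C)(C)C)=CC[C@@H]2C1=O
A2 | alternative 1 | 2-methoxy-5-methyl-1,4-benzoquinone | COC1=CC(=O)C(C)=CC1=O
A3 | alternative 1 | 2-(trimethylsilyloxy)buta-1,3-diene | C=CC(=C)O[Si](C)(C)C
A4 | alternative 2 | (7R,8S,10R)-8α-hydroxyeudesma-4,11-dien-3-one | C=C(C)[C@H]1CC2=C(C)C(=O)CC[C@]2(C)C[C@@H]1O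
A5 | alternative 2 | 2-[(1R)-1,3-dimethyl-2-(3-methylbut-2-en-1-yl)-4-oxocyclohex-2-en-1-yl]acetaldehyde | CC(C)=CCC1=C(C)C(=O)CC[C@]1(C)CC=O
A6 | alternative 3 | (7R,8S,10S)-8α-(tert-butyldimethylsilyloxy)eudesma-1,4,11-trien-3-one | C=C(C)[C@H]1CC2=C(C)C(=O)C=C[C@]2(C)C[C@@H]1O[Si](C)(C)C(C)(C)C
A7 | alternative 3 | (2R,3R)-2-(tert-butyldimethylsilyloxy)-3-[(3-hydroxy-2,6-dimethylphenyl)methyl]-4-methylpent-4-en-1-yl 4-methylbenzenesulfonate | C=C(C)[C@@H](Cc1c(C)ccc(O)c1C)[C@@H](O[Si](C)(C)C(C)(C)C)COS(=O)(=O)c1ccc(C)cc1
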